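## Structural features

The target is the mono-(3-methylbut-2-enyl) ether of the 8–8' lignan (+)-pinoresinol. Two tetrahydrofuran rings, ring A (C7–O–C9'–C8'–C8) and ring B (C7'–O–C9–C8–C8'), share the C8–C8' bond in a cis-fused 3,7-dioxabicyclo[3.3.0]octane. Each ring carries one 3-methoxy-4-oxyphenyl group on the carbon next to its oxygen: C7 (free phenol half) and C7' (prenyloxy half). Both aryl groups lie on the convex (exo) face, and the four contiguous stereocentres are 7S, 8R, 8'R, 7'S. The skeleton is C2-symmetric; only OH versus O-prenyl breaks the symmetry. The fragile sites are the two benzylic C–O bonds para to oxygen donors (acid ionises them, which epimerises or opens the rings), the free phenol, and the prenyl ether (acid, borane, carbenoids). The cis fusion is not the problem, because only cis can exist. The real difficulty is the configuration at the two benzylic carbons, where exo and endo differ little in energy, and telling the two nearly identical aryl rings apart. The key step exploits the C7–C8 bond: C7 is a benzylic ether carbon whose hydrogens are activated by the ring A oxygen and the aryl group. C8 becomes the alpha carbon of a butyrolactone once C9 of ring B is raised to a carbonyl, so a carbenoid at C8 sits five atoms from the C7–H bonds of an arylmethyl ether on C9'.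

## Logic of the disconnections

24 to 23: the phenolic O–Si bond on the C7 aryl ring is cut. The free phenol para to C7 is the most sensitive site, so it stays masked to the end, and the donor silyl ether is what lets C7 ionise in step 14. There is no skeletal gain but a large gain in robustness. The forward step must be non-acidic and spare the allylic ether, which points to fluoride.

23 to 21 and 22: the aryl O–CH2 bond of the prenyl ether is cut. The alkene of 22 would not survive borane, the carbenoid or the Lewis acid steps. This removes the only alkene and makes the end convergent. It demands that 21 has exactly one free phenol.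

21 to 20: the aryl O–S bond on the C7' ring is cut. An electron-withdrawing mask is wanted on this ring until C7 has been corrected, so that C7'–O cannot ionise. The unmasking must spare the aryl silyl ether.

20 to 19: no skeletal bond changes; the C7–O bond of ring A is opened and re-formed so that C7 is inverted. The C–H insertion cannot be expected to put the C7 aryl group exo, so the route plans for the endo epimer. The demand is that only C7 ionises and that the exo epimer can be separated from an equilibrium with a small bias.

19 to 17 to 16: the C9–O bond of ring B is cut and C9 is raised to the lactone carbonyl. The carbonyl is what makes C8 a carbenoid site. The forward reclosure must leave the C7'–O bond untouched (retention at C7'), which a primary sulfonate displacement does.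

16 to 15: the C7–C8 bond is cut, which opens ring A. This is the key simplification: the bicycle becomes a monocyclic trans-lactone carrying an arylmethyl ether, and two stereocentres disappear. The forward step must choose the benzylic C7–H over all other C–H bonds and give the cis fusion.

15 to 13: the C8=N2 bond is cut. The diazo group is put on last because it is the least robust function. The forward step must place it at C8 without epimerising C8' or C7'.

13 to 12 and 4: the O–C7 bond of the arylmethyl ether is cut. This separates the two aryl halves, each from 1. The etherification must run without alkoxide, which would open or isomerise the lactone.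

12 to 11 to 10: C9' is raised from CH2OH through the acid to the N-acyl oxazolidinone, and the N–C9' bond is cut. This exposes the aldol retron. The forward reduction must distinguish the acid from the lactone.

10 to 8 and 5: the C7'–C8' bond (aldol) and the lactone O–C9 acyl bond are cut. Both stereocentres of the lactone come from one auxiliary-controlled syn-aldol, and the trans arrangement follows from it. The enolate must form only next to the imide carbonyl.

8 to 6 and 7, 5 to 1, and 4 to 3 to 2 to 1: N-acyl, O-sulfonyl, O-silyl and imidate bonds are cut. These are protecting-group and activation steps on commercial materials with no selectivity demand beyond chemoselectivity.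

## Other disconnections considered

Alternative 1: The cut is C8–C8' together with C7'–O, so both rings come from an acyclic ether, the epoxide A2 (C7 already set, cinnamyl ether on its oxygen, oxirane across C8–C9).
- Forward step: Cp2TiCl (trivalent titanium) opens the oxirane to a C8 radical. 5-exo addition to the cinnamyl alkene forms C8–C8' and ring A. Iodine then oxidises the benzylic C7' centre and the C9 oxygen closes ring B, giving A1, which is the same compound as 23.
- In favour: one flask makes two rings, C8–C8', C7'–O and three stereocentres. C7 is fixed beforehand, and the C7' aryl group is placed by oxygen attack on a flat benzylic centre, the closure mode that favours exo.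
- Better than the chosen plan: on the configuration of the benzylic carbons and on step count. A1 needs only step 17 and no equilibration like step 14.
- Against: the prenyl alkene and two electron-rich rings must survive iodine. Both the cis relation of C8/C8' and the trans relation of C7/C8 rest on the conformational preference of one radical cyclisation. Titanium is stoichiometric.
- Comparison: the chosen plan is the equal in how securely C8' and C7' are set (auxiliary aldol) and better in functional-group tolerance.

Alternative 2: The cut is C7–O and C7–C8, with C8'–C9' formed by migration.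
- Forward step: SnCl4 condenses 2 with the diol A4 to an oxocarbenium ion on the C9' oxygen. The alkene adds through a chair-like six-membered transition state (C7–C8), and the ring bond to C9' shifts from C7' to C8'. This contracts the ring to ring A and unveils the C7' aldehyde in A3.
- In favour: it is convergent and takes its chirality from a cheap chiral-pool diol, the equal of an auxiliary.
- Better than the chosen plan: the chair places the aryl group and the C9 substituent trans, so C7 and C8 arrive with the relative configuration of the target.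
- Against: C8' emerges trans to C9, but ring B needs cis. That means epimerising alpha to the aldehyde towards the less stable isomer. C7' must then be made by aryl addition to the aldehyde with weak facial control, and ring B still has to be closed. SnCl4 meets a silyl ether and an electron-rich aldehyde.
- Comparison: both plans build ring A first. The chosen plan has C7' and C8' fixed before its key step, whereas this one has to repair C8' and create C7' afterwards. In step count it is no better and probably longer.

Alternative 3: The cut is C7'–C8' and C8–C9: ring B by a (3+2) cycloaddition across the C8=C8' bond of the butenolide A6, which already carries the C7 aryl group.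
- Forward step: CsF turns the chloro silylmethyl ether A7 into the carbonyl ylide, which adds anti to the C7 aryl group and gives A5.
- In favour: it is the most convergent plan, with two C–C bonds, ring B and three stereocentres in one step. The cis fusion is automatic, which is the equal of the chosen plan. The prenyl ether is carried from the start.
- Better than the chosen plan: on step economy, since A5 is two or three steps from the target and the phenols need no late differentiation.
- Against: C7' depends on the endo/exo orientation of a small, short-lived ylide, with no strong bias for exo. This is the same kind of weakness as C7 in the chosen plan, but it cannot be corrected by acid because the prenyl ether is present. A6 has an acidic benzylic C7 hydrogen and may racemise under fluoride. The lactone must later be reduced with a Lewis acid beside the prenyl ether.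

Key step: step 11

Remark on the chemistry: acetate-bridged dirhodium carbenoids are expected to close such 2-aryl tetrahydrofurans with the aryl group cis to the carbonyl, so 16 is drawn as the C7-endo epimer and C7 is inverted in step 14. The lactone-side phenol is carried as a tosylate, not an acyl ester, because it must pass LiOOH and LiBH4.

## Route

Step 1
Reactants: 1 vanillin
Product: 2 3-methoxy-4-(triisopropylsilyloxy)benzaldehyde
Conditions: iPr3SiCl, imidazole, DMF, rt
Reagents that add atoms: triisopropylsilyl chloride, CC(C)[Si](Cl)(C(C)C)C(C)C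
Why: Imidazole-mediated silylation of the phenol; the bulky silyl ether should survive hydride, enolate, carbenoid and Lewis acid steps and leave with fluoride at the end.

Step 2
Reactants: 2 3-methoxy-4-(triisopropylsilyloxy)benzaldehyde
Product: 3 [3-methoxy-4-(triisopropylsilyloxy)phenyl]methanol
Conditions: NaBH4, MeOH, 0 °C
Reagents that add atoms: none
Why: Borohydride reduction of an aryl aldehyde; the aryl silyl ether is inert at 0 °C.

Step 3
Reactants: 3 [3-methoxy-4-(triisopropylsilyloxy)phenyl]methanol
Product: 4 3-methoxy-4-(triisopropylsilyloxy)benzyl 2,2,2-trichloroacetimidate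
Conditions: Cl3CCN, DBU (10 mol%), CH2Cl2, 0 °C; used crude
Reagents that add atoms: trichloroacetonitrile, N#CC(Cl)(Cl)Cl
Why: Base-catalysed addition of the alcohol to the nitrile (trichloroacetimidate formation) gives a benzyl donor that reacts under mild acid, so no alkoxide meets the lactone in step 9.

Step 4
Reactants: 1 vanillin
Product: 5 4-formyl-2-methoxyphenyl 4-methylbenzenesulfonate
Conditions: TsCl, Et3N, DMAP (5 mol%), CH2Cl2, 0 °C to rt
Reagents that add atoms: 4-methylbenzenesulfonyl chloride, Cc1ccc(cc1)S(Cl)(=O)=O
Why: Sulfonylation of the phenol; the tosylate withstands LiOOH, borane, enolates and the carbenoid, and keeps this ring electron-poor so that C7'–O does not ionise in step 14.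

Step 5
Reactants: 6 (S)-4-benzyl-1,3-oxazolidin-2-one; 7 methyl 4-chloro-4-oxobutanoate
Product: 8 methyl 4-[(4S)-4-benzyl-2-oxo-1,3-oxazolidin-3-yl]-4-oxobutanoate
Conditions: n-BuLi, THF, −78 °C; then 7, −78 to 0 °C
Reagents that add atoms: none
Why: N-acylation of the lithiated oxazolidinone by the acid chloride, which reacts far faster than the methyl ester end.

Step 6
Reactants: 8 methyl 4-[(4S)-4-benzyl-2-oxo-1,3-oxazolidin-3-yl]-4-oxobutanoate; 5 4-formyl-2-methoxyphenyl 4-methylbenzenesulfonate
Product: 10 (4S)-4-benzyl-3-{[(2S,3S)-2-[3-methoxy-4-(tosyloxy)phenyl]-5-oxotetrahydrofuran-3-yl]carbonyl}-1,3-oxazolidin-2-one, via syn-aldol adduct 9 (not isolated)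
Conditions: Bu2BOTf, iPr2NEt, CH2Cl2, −78 to 0 °C; 5, −78 to 0 °C; pH 7 buffer, MeOH, H2O2; then PPTS (cat.), toluene, 60 °C
Reagents that add atoms: none
Why: Evans syn-aldol: the Z-boron enolate forms only next to the imide and reacts through a Zimmerman–Traxler chair, with the auxiliary benzyl group blocking one face, which sets C8' and C7' (3S,4S in 9). The gamma-hydroxy ester then lactonises by acyl substitution, and the syn adduct necessarily gives the trans 2,3-disubstituted lactone.

Step 7
Reactants: 10 (4S)-4-benzyl-3-{[(2S,3S)-2-[3-methoxy-4-(tosyloxy)phenyl]-5-oxotetrahydrofuran-3-yl]carbonyl}-1,3-oxazolidin-2-one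
Product: 11 (2S,3S)-2-[3-methoxy-4-(tosyloxy)phenyl]-5-oxotetrahydrofuran-3-carboxylic acid
Conditions: LiOH, H2O2, THF–H2O, 0 °C; Na2SO3; HCl to pH 2
Reagents that add atoms: hydrogen peroxide, OO
Why: Hydroperoxide cleavage of the exocyclic imide carbonyl, the standard auxiliary removal, with the auxiliary recovered; any lactone opened by hydroxide recloses on acidification because only one gamma-lactone is possible.

Step 8
Reactants: 11 (2S,3S)-2-[3-methoxy-4-(tosyloxy)phenyl]-5-oxotetrahydrofuran-3-carboxylic acid
Product: 12 (4R,5S)-4-(hydroxymethyl)-5-[3-methoxy-4-(tosyloxy)phenyl]dihydrofuran-2(3H)-one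
Conditions: BH3·SMe2, THF, 0 °C to rt; MeOH
Reagents that add atoms: none
Why: Borane reduces a carboxylic acid (through the acyloxyborane) much faster than a lactone or an aryl sulfonate, and no basic alkoxide is formed that could move the lactone onto the new hydroxyl.

Step 9
Reactants: 12 (4R,5S)-4-(hydroxymethyl)-5-[3-methoxy-4-(tosyloxy)phenyl]dihydrofuran-2(3H)-one; 4 3-methoxy-4-(triisopropylsilyloxy)benzyl 2,2,2-trichloroacetimidate
Product: 13 (4R,5S)-4-({[3-methoxy-4-(triisopropylsilyloxy)phenyl]methoxy}methyl)-5-[3-methoxy-4-(tosyloxy)phenyl]dihydrofuran-2(3H)-one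
Conditions: camphorsulfonic acid (10 mol%), CH2Cl2, 0 °C to rt
Reagents that add atoms: none
Why: Acid-catalysed O-benzylation with a trichloroacetimidate, as used for 4-methoxybenzyl ethers; the donor ionises easily and the lactone is not exposed to base.

Step 10
Reactants: 13 (4R,5S)-4-({[3-methoxy-4-(triisopropylsilyloxy)phenyl]methoxy}methyl)-5-[3-methoxy-4-(tosyloxy)phenyl]dihydrofuran-2(3H)-one
Product: 15 (4R,5S)-3-diazo-4-({[3-methoxy-4-(triisopropylsilyloxy)phenyl]methoxy}methyl)-5-[3-methoxy-4-(tosyloxy)phenyl]dihydrofuran-2(3H)-one, via 3-trifluoroacetyl lactone 14 (not isolated)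
Conditions: LiN(SiMe3)2, THF, −78 °C; CF3CO2CH2CF3; then MsN3, Et3N, H2O, MeCN, rt
Reagents that add atoms: methanesulfonyl azide, CS(=O)(=O)N=[N+]=[N-]
Why: Detrifluoroacetylative diazo transfer: C-acylation of the lactone enolate activates C8, and the sulfonyl azide then delivers N2 with loss of the trifluoroacetyl group. C8' and C7' carry no leaving group or acidic hydrogen that the enolate could disturb.

Step 11
Reactants: 15 (4R,5S)-3-diazo-4-({[3-methoxy-4-(triisopropylsilyloxy)phenyl]methoxy}methyl)-5-[3-methoxy-4-(tosyloxy)phenyl]dihydrofuran-2(3H)-one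
Product: 16 (3S,3aR,6R,6aS)-6-[3-methoxy-4-(triisopropylsilyloxy)phenyl]-3-[3-methoxy-4-(tosyloxy)phenyl]tetrahydro-1H,3H-furo[3,4-c]furan-1-one (cis-fused 9-oxo lactone, C7 aryl endo, C7' aryl exo)
Conditions: Rh2(OAc)4 (2 mol%), CH2Cl2, reflux, slow addition of 15 at high dilution
Reagents that add atoms: none
Why: Rh2(OAc)4 binds the diazo carbon of 15, dinitrogen leaves, and the electrophilic carbenoid at C8 takes up a benzylic C7–H bond through a three-centre transition state with hydride-transfer character that forms C7–C8 and releases the catalyst. The closest known reaction type is the dirhodium tetracarboxylate-catalysed intramolecular C–H insertion of alpha-diazo esters and lactones into C–H bonds next to an ether oxygen, which gives tetrahydrofurans with the carbonyl on C3. Ring A closes as a 1,5 insertion: C8, C8', C9', the ether oxygen and C7 form the five-membered ring in a compact cyclic transition state. C8 is set by the substrate, because the tether hangs from C8' and can reach the carbenoid only on the face that carries C9', so the fusion can only be cis (8S in 16; the letter differs from the target only because C9 is a carbonyl). C7 is set in the same transition state: the dirhodium core and its acetate wall occupy the convex side next to C8, so the aryl group should turn to the concave side and end cis to the lactone carbonyl (7R, endo), which is not what the target needs and is inverted at this one centre in step 14. What the step must deliver is site selectivity and the cis fusion: the two C7–H bonds are the only C–H bonds five atoms from C8 that are activated by both oxygen and an electron-rich aryl group, 15 contains no alkene, and the sulfonate makes the lactone aryl ring a poor partner for the carbenoid. Slow addition at high dilution keeps carbene dimers down, and the 1,2-shift of the C8' hydrogen, the usual competitor of alkyl-substituted carbenoids, has to lose against an insertion that is intramolecular and electronically favoured.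

Step 12
Reactants: 16 (3S,3aR,6R,6aS)-6-[3-methoxy-4-(triisopropylsilyloxy)phenyl]-3-[3-methoxy-4-(tosyloxy)phenyl]tetrahydro-1H,3H-furo[3,4-c]furan-1-one
Product: 17 (S)-{(3R,4R,5R)-4-(hydroxymethyl)-5-[3-methoxy-4-(triisopropylsilyloxy)phenyl]tetrahydrofuran-3-yl}[3-methoxy-4-(tosyloxy)phenyl]methanol
Conditions: LiBH4, THF, 0 °C to rt
Reagents that add atoms: none
Why: Borohydride reduction of the gamma-lactone to the 1,4-diol; benzylic ethers, the aryl sulfonate and the aryl silyl ether do not react, and no C–O bond at C7 or C7' is broken.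

Step 13
Reactants: 17 (S)-{(3R,4R,5R)-4-(hydroxymethyl)-5-[3-methoxy-4-(triisopropylsilyloxy)phenyl]tetrahydrofuran-3-yl}[3-methoxy-4-(tosyloxy)phenyl]methanol
Product: 19 (1R,3aR,4S,6aR)-1-[3-methoxy-4-(triisopropylsilyloxy)phenyl]-4-[3-methoxy-4-(tosyloxy)phenyl]tetrahydro-1H,3H-furo[3,4-c]furan, via primary mesylate 18 (not isolated)
Conditions: MsCl (1.1 equiv), Et3N, CH2Cl2, −20 °C to rt
Reagents that add atoms: none
Why: Selective sulfonylation of the primary alcohol, then intramolecular Williamson displacement (5-exo-tet) by the benzylic hydroxyl closes ring B. The C7'–O bond is never broken, so C7' keeps its configuration, and the electron-poor aryl ring suppresses ionisation at C7'.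

Step 14
Reactants: 19 (1R,3aR,4S,6aR)-1-[3-methoxy-4-(triisopropylsilyloxy)phenyl]-4-[3-methoxy-4-(tosyloxy)phenyl]tetrahydro-1H,3H-furo[3,4-c]furan
Product: 20 (1S,3aR,4S,6aR)-1-[3-methoxy-4-(triisopropylsilyloxy)phenyl]-4-[3-methoxy-4-(tosyloxy)phenyl]tetrahydro-1H,3H-furo[3,4-c]furan
Conditions: BF3·OEt2 (0.2 equiv), CH2Cl2, −20 to 0 °C, to equilibrium; chromatography, recovered 19 resubmitted
Reagents that add atoms: none
Why: Lewis-acid epimerisation of a benzylic ether centre, the known acid equilibration of furofuran lignans: the C7–O bond ionises reversibly to the 4-silyloxybenzyl cation and the C9' oxygen recloses. Only C7 reacts because the other aryl ring is deactivated by the sulfonate. The exo aryl arrangement is the more stable one but should be favoured only modestly, hence the separation and recycling.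

Step 15
Reactants: 20 (1S,3aR,4S,6aR)-1-[3-methoxy-4-(triisopropylsilyloxy)phenyl]-4-[3-methoxy-4-(tosyloxy)phenyl]tetrahydro-1H,3H-furo[3,4-c]furan
Product: 21 2-methoxy-4-{(1S,3aR,4S,6aR)-4-[3-methoxy-4-(triisopropylsilyloxy)phenyl]tetrahydro-1H,3H-furo[3,4-c]furan-1-yl}phenol
Conditions: Mg, MeOH, rt
Reagents that add atoms: none
Why: Single-electron reductive cleavage of the aryl sulfonate S–O bond by magnesium in methanol frees the phenol; benzylic ethers are not reduced at this potential and the hindered aryl silyl ether should outlast the mildly basic medium.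

Step 16
Reactants: 21 2-methoxy-4-{(1S,3aR,4S,6aR)-4-[3-methoxy-4-(triisopropylsilyloxy)phenyl]tetrahydro-1H,3H-furo[3,4-c]furan-1-yl}phenol; 22 prenyl bromide (1-bromo-3-methylbut-2-ene)
Product: 23 (1S,3aR,4S,6aR)-1-[3-methoxy-4-(triisopropylsilyloxy)phenyl]-4-[3-methoxy-4-(3-methylbut-2-enyloxy)phenyl]tetrahydro-1H,3H-furo[3,4-c]furan
Conditions: K2CO3, acetone, 50 °C
Reagents that add atoms: none
Why: Williamson etherification of the only free phenol with a primary allylic bromide (SN2 at CH2); the furofuran is stable to carbonate.

Step 17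
Reactants: 23 (1S,3aR,4S,6aR)-1-[3-methoxy-4-(triisopropylsilyloxy)phenyl]-4-[3-methoxy-4-(3-methylbut-2-enyloxy)phenyl]tetrahydro-1H,3H-furo[3,4-c]furan
Product: 24 2-methoxy-4-{(1S,3aR,4S,6aR)-4-[3-methoxy-4-(3-methylbut-2-enyloxy)phenyl]tetrahydro-1H,3H-furo[3,4-c]furan-1-yl}phenol (target)
Conditions: Bu4NF, THF, 0 °C; aq NH4Cl
Reagents that add atoms: none
Why: Fluoride cleavage of the aryl silyl ether, driven by the Si–F bond; cold, non-acidic conditions leave the prenyl ether and both benzylic ethers untouched, so no stereocentre is at risk.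

## Compound list

1 | vanillin (4-hydroxy-3-methoxybenzaldehyde) | COc1cc(C=O)ccc1O | starting material
2 | 3-methoxy-4-(triisopropylsilyloxy)benzaldehyde | COc1cc(C=O)ccc1O[Si](C(C)C)(C(C)C)C(C)C | intermediate
3 | [3-methoxy-4-(triisopropylsilyloxy)phenyl]methanol | COc1cc(CO)ccc1O[Si](C(C)C)(C(C)C)C(C)C | intermediate
4 | 3-methoxy-4-(triisopropylsilyloxy)benzyl 2,2,2-trichloroacetimidate | COc1cc(COC(=N)C(Cl)(Cl)Cl)ccc1O[Si](C(C)C)(C(C)C)C(C)C | intermediate
5 | 4-formyl-2-methoxyphenyl 4-methylbenzenesulfonate | COc1cc(C=O)ccc1OS(=O)(=O)c1ccc(C)cc1 | intermediate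
6 | (S)-4-benzyl-1,3-oxazolidin-2-one | O=C1N[C@@H](Cc2ccccc2)CO1 | starting material
7 | methyl 4-chloro-4-oxobutanoate | COC(=O)CCC(Cl)=O | starting material
8 | methyl 4-[(4S)-4-benzyl-2-oxo-1,3-oxazolidin-3-yl]-4-oxobutanoate | COC(=O)CCC(=O)N1[C@@H](Cc2ccccc2)COC1=O | intermediate
9 | methyl (3S,4S)-3-{[(4S)-4-benzyl-2-oxo-1,3-oxazolidin-3-yl]carbonyl}-4-hydroxy-4-[3-methoxy-4-(tosyloxy)phenyl]butanoate | COC(=O)C[C@H](C(=O)N1[C@@H](Cc2ccccc2)COC1=O)[C@H](O)c1ccc(OS(=O)(=O)c2ccc(C)cc2)c(OC)c1 | intermediate
10 | (4S)-4-benzyl-3-{[(2S,3S)-2-[3-methoxy-4-(tosyloxy)phenyl]-5-oxotetrahydrofuran-3-yl]carbonyl}-1,3-oxazolidin-2-one | O=C1OC[C@H](Cc2ccccc2)N1C(=O)[C@H]3CC(=O)O[C@@H]3c4ccc(OS(=O)(=O)c5ccc(C)cc5)c(OC)c4 | intermediate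
11 | (2S,3S)-2-[3-methoxy-4-(tosyloxy)phenyl]-5-oxotetrahydrofuran-3-carboxylic acid | OC(=O)[C@H]1CC(=O)O[C@@H]1c2ccc(OS(=O)(=O)c3ccc(C)cc3)c(OC)c2 | intermediate
12 | (4R,5S)-4-(hydroxymethyl)-5-[3-methoxy-4-(tosyloxy)phenyl]dihydrofuran-2(3H)-one | OC[C@H]1CC(=O)O[C@@H]1c2ccc(OS(=O)(=O)c3ccc(C)cc3)c(OC)c2 | intermediate
13 | (4R,5S)-4-({[3-methoxy-4-(triisopropylsilyloxy)phenyl]methoxy}methyl)-5-[3-methoxy-4-(tosyloxy)phenyl]dihydrofuran-2(3H)-one | CC(C)[Si](C(C)C)(C(C)C)Oc1ccc(cc1OC)COC[C@H]2CC(=O)O[C@@H]2c3ccc(OS(=O)(=O)c4ccc(C)cc4)c(OC)c3 | intermediate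
14 | 3-(trifluoroacetyl) derivative of 13 (C3 epimers and enol) | CC(C)[Si](C(C)C)(C(C)C)Oc1ccc(cc1OC)COC[C@H]2C(C(=O)C(F)(F)F)C(=O)O[C@@H]2c3ccc(OS(=O)(=O)c4ccc(C)cc4)c(OC)c3 | intermediate
15 | (4R,5S)-3-diazo-4-({[3-methoxy-4-(triisopropylsilyloxy)phenyl]methoxy}methyl)-5-[3-methoxy-4-(tosyloxy)phenyl]dihydrofuran-2(3H)-one | CC(C)[Si](C(C)C)(C(C)C)Oc1ccc(cc1OC)COC[C@H]2C(=[N+]=[N-])C(=O)O[C@@H]2c3ccc(OS(=O)(=O)c4ccc(C)cc4)c(OC)c3 | intermediate
16 | (3S,3aR,6R,6aS)-6-[3-methoxy-4-(triisopropylsilyloxy)phenyl]-3-[3-methoxy-4-(tosyloxy)phenyl]tetrahydro-1H,3H-furo[3,4-c]furan-1-one | CC(C)[Si](C(C)C)(C(C)C)Oc1ccc(cc1OC)[C@@H]2OC[C@H]3[C@@H]2C(=O)O[C@@H]3c4ccc(OS(=O)(=O)c5ccc(C)cc5)c(OC)c4 | intermediate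
17 | (S)-{(3R,4R,5R)-4-(hydroxymethyl)-5-[3-methoxy-4-(triisopropylsilyloxy)phenyl]tetrahydrofuran-3-yl}[3-methoxy-4-(tosyloxy)phenyl]methanol | CC(C)[Si](C(C)C)(C(C)C)Oc1ccc(cc1OC)[C@@H]2OC[C@@H]([C@@H]2CO)[C@H](O)c3ccc(OS(=O)(=O)c4ccc(C)cc4)c(OC)c3 | intermediate
18 | primary methanesulfonate of 17 (on the CH2OH group) | CC(C)[Si](C(C)C)(C(C)C)Oc1ccc(cc1OC)[C@@H]2OC[C@@H]([C@@H]2COS(C)(=O)=O)[C@H](O)c3ccc(OS(=O)(=O)c4ccc(C)cc4)c(OC)c3 | intermediate
19 | (1R,3aR,4S,6aR)-1-[3-methoxy-4-(triisopropylsilyloxy)phenyl]-4-[3-methoxy-4-(tosyloxy)phenyl]tetrahydro-1H,3H-furo[3,4-c]furan | CC(C)[Si](C(C)C)(C(C)C)Oc1ccc(cc1OC)[C@@H]2OC[C@H]3[C@@H]2CO[C@@H]3c4ccc(OS(=O)(=O)c5ccc(C)cc5)c(OC)c4 | intermediate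
20 | (1S,3aR,4S,6aR)-1-[3-methoxy-4-(triisopropylsilyloxy)phenyl]-4-[3-methoxy-4-(tosyloxy)phenyl]tetrahydro-1H,3H-furo[3,4-c]furan | CC(C)[Si](C(C)C)(C(C)C)Oc1ccc(cc1OC)[C@H]2OC[C@H]3[C@@H]2CO[C@@H]3c4ccc(OS(=O)(=O)c5ccc(C)cc5)c(OC)c4 | intermediate
21 | 2-methoxy-4-{(1S,3aR,4S,6aR)-4-[3-methoxy-4-(triisopropylsilyloxy)phenyl]tetrahydro-1H,3H-furo[3,4-c]furan-1-yl}phenol | CC(C)[Si](C(C)C)(C(C)C)Oc1ccc(cc1OC)[C@H]2OC[C@H]3[C@@H]2CO[C@@H]3c4ccc(O)c(OC)c4 | intermediate
22 | prenyl bromide (1-bromo-3-methylbut-2-ene) | CC(C)=CCBr | starting material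
23 | (1S,3aR,4S,6aR)-1-[3-methoxy-4-(triisopropylsilyloxy)phenyl]-4-[3-methoxy-4-(3-methylbut-2-enyloxy)phenyl]tetrahydro-1H,3H-furo[3,4-c]furan | CC(C)[Si](C(C)C)(C(C)C)Oc1ccc(cc1OC)[C@H]2OC[C@H]3[C@@H]2CO[C@@H]3c4ccc(OCC=C(C)C)c(OC)c4 | intermediate
24 | 2-methoxy-4-{(1S,3aR,4S,6aR)-4-[3-methoxy-4-(3-methylbut-2-enyloxy)phenyl]tetrahydro-1H,3H-furo[3,4-c]furan-1-yl}phenol | COc1cc([C@H]2OC[C@H]3[C@@H]2CO[C@@H]3c2ccc(OCC=C(C)C)c(OC)c2)ccc1O | target

## Step count and least certain steps

Total: 17 steps. Longest linear sequence: 13 steps (steps 4 and 6 to 17, from 1 to 24).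

Step 11 (key step). The most likely failure is migration of the C8' hydrogen to the carbenoid carbon, which gives the butenolide. Attack of the carbenoid on the electron-rich benzyl ring or carbene dimerisation may also compete, so that little insertion occurs. A change of facial preference at C7 would not be a loss, because the exo epimer would simply join the route at 20 after steps 12 and 13. The fallback sets out from 12 and comes back at 16 without a carbenoid. 12 is esterified with 3-methoxy-4-(triisopropylsilyloxy)benzoic acid (dicyclohexylcarbodiimide, DMAP) to the aroyl ester [(2S,3R)-2-[3-methoxy-4-(tosyloxy)phenyl]-5-oxotetrahydrofuran-3-yl]methyl 3-methoxy-4-(triisopropylsilyloxy)benzoate F1. LiN(SiMe3)2 (2.2 equiv, THF, −78 to 0 °C) then brings about an intramolecular Claisen acyl transfer from oxygen to C8, and on acidic work-up the alpha-aroyl lactone closes to the cyclic hemiketal (3S,3aR,6aS)-6-hydroxy-6-[3-methoxy-4-(triisopropylsilyloxy)phenyl]-3-[3-methoxy-4-(tosyloxy)phenyl]tetrahydro-1H,3H-furo[3,4-c]furan-1-one F2. Ionic hydrogenation (Et3SiH, BF3·OEt2, CH2Cl2, −78 °C) of the ring A oxocarbenium ion should deliver hydride on the convex face and so give 16.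

Step 14. The equilibrium between the C7 epimers is expected to lie close to balance, so enrichment per pass is small and repeated recycling is needed. Slow loss of the silyl group or intermolecular capture of the benzylic cation may add to this. The fallback sets out from 12 and comes back at 20; it places the aryl group by attack on the convex face instead of by equilibration. Alpha-formylation of 12 (LiN(SiMe3)2, ethyl formate) and treatment with methanol and camphorsulfonic acid gives the bicyclic acetal (3S,3aR,6aS)-6-methoxy-3-[3-methoxy-4-(tosyloxy)phenyl]tetrahydro-1H,3H-furo[3,4-c]furan-1-one F3. LiBH4 reduces the lactone to (S)-[(3R,4R)-4-(hydroxymethyl)-5-methoxytetrahydrofuran-3-yl][3-methoxy-4-(tosyloxy)phenyl]methanol F4, and MsCl with Et3N closes ring B as in step 13 to (3aR,4S,6aR)-1-methoxy-4-[3-methoxy-4-(tosyloxy)phenyl]tetrahydro-1H,3H-furo[3,4-c]furan F5. Lewis-acid C-arylation of this acetal (BF3·OEt2 with the aryltrifluoroborate or diarylzinc made from 4-bromo-2-methoxy-1-(triisopropylsilyloxy)benzene) should add the aryl group trans to the ring fusion and give 20.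

Step 15. The methoxide that builds up in the flask may strip the aryl silyl ether before the sulfonate is fully cleaved, which would remove the difference between the two phenols. The fallback sets out from 20 and comes back at 24. Both masks are removed on purpose (KOH, MeOH–THF, reflux) to give (+)-pinoresinol F6. Because its two phenols are related by the C2 axis, alkylation with a substoichiometric amount of 22 (K2CO3, acetone) can give only one mono-ether, which is 24; unreacted F6 is recovered and the bis-ether is separated.

Step 9. The electron-rich imidate 4 may ionise and condense with itself, or decay on storage, faster than it benzylates the hindered primary alcohol. The fallback sets out from 12 (with 2 as the partner) and comes back at 13 by reductive etherification. 12 is silylated (Me3SiCl, Et3N) to (4R,5S)-5-[3-methoxy-4-(tosyloxy)phenyl]-4-[(trimethylsilyloxy)methyl]dihydrofuran-2(3H)-one F7. This is combined with aldehyde 2 and Et3SiH under catalytic Me3SiOTf at −78 °C, so that the mixed oxocarbenium ion is reduced to the benzyl ether 13.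

## Further compounds

F1 | step 11 | [(2S,3R)-2-[3-methoxy-4-(tosyloxy)phenyl]-5-oxotetrahydrofuran-3-yl]methyl 3-methoxy-4-(triisopropylsilyloxy)benzoate | CC(C)[Si](C(C)C)(C(C)C)Oc1ccc(cc1OC)C(=O)OC[C@H]2CC(=O)O[C@@H]2c3ccc(OS(=O)(=O)c4ccc(C)cc4)c(OC)c3
F2 | step 11 | (3S,3aR,6aS)-6-hydroxy-6-[3-methoxy-4-(triisopropylsilyloxy)phenyl]-3-[3-methoxy-4-(tosyloxy)phenyl]tetrahydro-1H,3H-furo[3,4-c]furan-1-one (hemiketal carbon unassigned) | CC(C)[Si](C(C)C)(C(C)C)Oc1ccc(cc1OC)C2(O)OC[C@H]3[C@@H]2C(=O)O[C@@H]3c4ccc(OS(=O)(=O)c5ccc(C)cc5)c(OC)c4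
F3 | step 14 | (3S,3aR,6aS)-6-methoxy-3-[3-methoxy-4-(tosyloxy)phenyl]tetrahydro-1H,3H-furo[3,4-c]furan-1-one (acetal carbon unassigned) | COC2OC[C@H]3[C@@H]2C(=O)O[C@@H]3c4ccc(OS(=O)(=O)c5ccc(C)cc5)c(OC)c4
F4 | step 14 | (S)-[(3R,4R)-4-(hydroxymethyl)-5-methoxytetrahydrofuran-3-yl][3-methoxy-4-(tosyloxy)phenyl]methanol | COC2OC[C@@H]([C@@H]2CO)[C@H](O)c3ccc(OS(=O)(=O)c4ccc(C)cc4)c(OC)c3
F5 | step 14 | (3aR,4S,6aR)-1-methoxy-4-[3-methoxy-4-(tosyloxy)phenyl]tetrahydro-1H,3H-furo[3,4-c]furan | COC2OC[C@H]3[C@@H]2CO[C@@H]3c4ccc(OS(=O)(=O)c5ccc(C)cc5)c(OC)c4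
F6 | step 15 | (+)-pinoresinol, 4,4'-[(1S,3aR,4S,6aR)-tetrahydro-1H,3H-furo[3,4-c]furan-1,4-diyl]bis(2-methoxyphenol) | COc1cc(ccc1O)[C@H]2OC[C@H]3[C@@H]2CO[C@@H]3c4ccc(O)c(OC)c4
F7 | step 9 | (4R,5S)-5-[3-methoxy-4-(tosyloxy)phenyl]-4-[(trimethylsilyloxy)methyl]dihydrofuran-2(3H)-one | C[Si](C)(C)OC[C@H]1CC(=O)O[C@@H]1c2ccc(OS(=O)(=O)c3ccc(C)cc3)c(OC)c2
A1 | alternative 1 | O-triisopropylsilyl ether of the target (identical with 23) | CC(C)[Si](C(C)C)(C(C)C)Oc1ccc(cc1OC)[C@H]2OC[C@H]3[C@@H]2CO[C@@H]3c4ccc(OCC=C(C)C)c(OC)c4
A2 | alternative 1 | 2-{(R)-[3-methoxy-4-(triisopropylsilyloxy)phenyl][(E)-3-(3-methoxy-4-(3-methylbut-2-enyloxy)phenyl)allyloxy]methyl}oxirane (oxirane carbon unassigned) | CC(C)[Si](C(C)C)(C(C)C)Oc1ccc(cc1OC)[C@@H](OC/C=C/c2ccc(OCC=C(C)C)c(OC)c2)C3CO3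
A3 | alternative 2 | 2-aryl-3-(benzoyloxymethyl)-4-formyltetrahydrofuran, all-trans, aryl = 3-methoxy-4-(triisopropylsilyloxy)phenyl | CC(C)[Si](C(C)C)(C(C)C)Oc1ccc(cc1OC)[C@H]2OC[C@@H](C=O)[C@@H]2COC(=O)c3ccccc3
A4 | alternative 2 | (2E,4R)-4,5-dihydroxypent-2-en-1-yl benzoate | OC[C@H](O)/C=C/COC(=O)c1ccccc1
A5 | alternative 3 | cis-fused 9'-oxo furofuran lactone with the pivalate on the C7 aryl ring and the prenyl ether on the C7' aryl ring | CC(C)(C)C(=O)Oc1ccc(cc1OC)[C@H]2OC(=O)[C@H]3[C@@H]2CO[C@@H]3c4ccc(OCC=C(C)C)c(OC)c4
A6 | alternative 3 | (S)-5-[3-methoxy-4-(pivaloyloxy)phenyl]furan-2(5H)-one | CC(C)(C)C(=O)Oc1ccc(cc1OC)[C@H]2OC(=O)C=C2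
A7 | alternative 3 | {[chloro(3-methoxy-4-(3-methylbut-2-enyloxy)phenyl)methoxy]methyl}trimethylsilane (racemic) | COc1cc(C(Cl)OC[Si](C)(C)C)ccc1OCC=C(C)C
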